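The trap in birch was to call the smaller charge the limiting reagent: D at 1.3 M stood below J at 1.61 M, yet Z stalled at 68% of the D charged.

all flasks: J 1.61 M

| run | D | temperature | remark | time |
|---|---|---|---|---|
| larch | 0.85 M | 55 °C | run made earlier |  |
| birch | 1.3 M | 75 °C | run made earlier |  |
| noon | 1.7 M | 90 °C |  | 8.0 min |
| dawn | 1.7 M | 60 °C |  | 8.0 min |
| winter | 1.7 M | 75 °C |  | 8.0 min |

- larch (time / min: Z / %): 4.00: 2; 8.00: 9; 15.0: 31; 50.0: 76
- birch (time / min: Z / %): 2.00: 26; 6.00: 60; 10.0: 68; 15.0: 68

(readings scatter by 1.5 percentage points)

- which flask leads in amount of Z, in percent of the D charged ("all alike" within 1.5 percentage points) (noon / dawn / winter / all alike)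
- how much Z is there at the end, in percent of the D charged: noon
- how much Z is there at the end, in percent of the D charged: dawn
- how much Z is there at the end, in percent of the D charged: winter

So I drew up a ledger for the J in birch, taking one J for each Z. The first entry was the Z at the plateau, 0.884 M. The second was the J not found in Z, 0.726 M, which I left open as an unknown loss. Beside them stood 0.416 M of D not turned into Z. I treated J as the limiting reagent, and the books gave 0.549 mole of Z per mole of J charged; I named this the J yield, Y.

Noon, dawn and winter hold the same J as birch, so extra D buys no extra Z in this ledger. Y then caps Z at 52.0% of the D charged. Winter runs at birch's temperature, and its 8.0 min lies between birch's readings at 6.00 min and 10.0 min, so I put winter close to that cap. The ledger gave noon the same cap and could not separate the two. Dawn, at 60 °C, is warmer than larch at 55 °C, so I placed it between larch's 9% and 31%.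

The forecast gave winter the lead, with 54% for noon, 27% for dawn and 60% for winter: “I expect winter to lead narrowly, though this is uncertain.”

The flasks gave winter the lead, with noon at 54.0%, dawn at 21.5% and winter at 58.0%.

    Z → Q (k = 4.72 × 10⁻⁵ /s, Ea = 123 kJ/mol)
    E + X → Z (k = 0.101 /M/s, Ea = 83.0 kJ/mol)
    J → X (k = 0.0276 /s, Ea = 95.0 kJ/mol)
    X → L (k = 0.0367 /s, Ea = 110 kJ/mol)
    D ⇌ E (K = 2.26, k = 0.0301 /s, Ea = 106 kJ/mol, ΔH = −34.0 kJ/mol)
    (constants at 90 °C)

Winter beat my cap by 6 percentage points, with Y at 0.613, and at 8.00 min winter held 0.545 M of L, a species my open entry had not named. Left longer, winter changed little: by 80.0 min, its Z read 58.9% and its Y 0.622. Noon was not at rest, although its J stood at 0% at 8.00 min: by 80.0 min, its Z fell to 44.0% as its Q rose from 1.11% to 11.1%, taking its Y from 0.570 to 0.465. Dawn still held 46% of its J at 8.00 min, and by 80.0 min its Z reached 65.8%, a Y of 0.695.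

The readings were computed for substances that don't exist.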